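You have to decide which reagent, if either, goes in slowly, and how slowly.

common to all: first nucleophile 0.600 M; time 8.0 min

| run | starting material | second nucleophile | remark |
|---|---|---|---|
| alpha | 0.40 M | 0.480 M | everything together at the start |
| eta | 0.40 M | 0.480 M (fed, over 30 s) | all else is in the flask from the start; the feed brings no volume worth counting |
| gamma | 0.40 M | 0.480 M (fed, over 5.0 min) | all else is in the flask from the start; the feed brings no volume worth counting |
| epsilon | 0.40 M (fed, over 5.0 min) | 0.480 M | all else is in the flask from the start; the feed brings no volume worth counting |

    starting material → intermediate (k1 = 0.012 s⁻¹)
    first nucleophile + intermediate ⇌ target (K2 = 1.5 L mol⁻¹, k2 = 1.1 L mol⁻¹ s⁻¹)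
    second nucleophile + intermediate → other capture product (k3 = 0.64 L mol⁻¹ s⁻¹)
    2 second nucleophile → homo dimer (k4 = 0.013 L mol⁻¹ s⁻¹)
    second nucleophile → decomposed reagent (k5 = 0.0036 s⁻¹)

- for a step with 2 of a species take k times the square, and two of it per event
- run time (alpha): 8.0 min

- the best flask by amount of target, in percent of the starting material charged; "all alike" if 1.5 percentage points covers them all (alpha / eta / gamma / epsilon / all alike)
- amount of target at the end, in percent of the starting material charged, alpha
- amount of target at the end, in percent of the starting material charged, eta
- amount of target at the end, in percent of the starting material charged, gamma
- amount of target at the end, in percent of the starting material charged, epsilon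

Follow one molecule of intermediate, with square brackets meaning concentration. At the start of alpha it meets the first nucleophile at 0.660 s⁻¹ and the second at 0.307 s⁻¹ (pseudo-first-order rates), and as target it returns at 0.733 s⁻¹. These are faster than the 0.012 s⁻¹ at which starting material gives intermediate, so I treat target and intermediate as one pool at equilibrium.

In that pool, target over intermediate is the equilibrium constant times [first nucleophile], 0.90 at the charge. That puts 47.4% of the pool in target. I call this fraction, ratio over one plus ratio, the target share.

But the second nucleophile drains the pool irreversibly, so I expect the final target to be the target share of what capture leaves. There is more second nucleophile than starting material, 1.20 to one, so the question is how much of it is wasted. At full charge it goes to dimer and decay at 0.00772 M s⁻¹, while alpha first makes intermediate at 0.00480 M s⁻¹, so in alpha the waste starts faster than the making.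

In epsilon, starting material enters at 0.00133 M s⁻¹, slower than that waste, so I rank epsilon first. In gamma, the second nucleophile enters at 0.00160 M s⁻¹, slower than the first making of intermediate, which gamma shares with alpha, so I expect it to stay dilute and rank gamma last. I put eta, whose feed is shorter than gamma's, below alpha. My reckoning stops at this order and gives no percentages.

The forecast names epsilon, with alpha 21%, eta 16.5%, gamma 4% and epsilon 24%, holding that “feeding the starting material slowly leaves the second nucleophile to dimerise and decay first”.

The simulation gives 15.1% for alpha, 11.5% for eta, 0.956% for gamma and 27.1% for epsilon, so epsilon is best. Epsilon ends with 32.9% as other capture product and 3.12% as starting material, with 81.9% of its first nucleophile left. At that remainder epsilon's target share is 42.4%, which gives 27.1% of target. The neighbour of gamma charged with 1.6 M of starting material ends with 45.6% of its first nucleophile, a target share of 29.1%. With 29.7% captured, that share gives 20.4%, and the neighbour holds 20.4% of target.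

The rate constants are those of an exercise.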